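**Retrosynthetic overview**

1. The target is a 3,4-dihydroisocoumarin: ring A (benzene, C4a–C5–C6–C7–C8–C8a, OH on C6 and C8) fused to ring B (δ-lactone, C1–O2–C3–C4–C4a–C8a), with (3R) and (9′S) carbinol centres; the last step removes three benzyl ethers by hydrogenolysis.
2. Key disconnection C4–C4a: ring B, the only ring made in the route (ring A is bought), is closed last by palladium-catalysed C(sp3)–H arylation of the terminal methyl group of an alkan-2-yl 2-bromobenzoate.
3. Enabling feature: with C4–C4a cut, C4 is simply the CH3 of an alkan-2-yl ester, and the C1–O2 ester of ring B holds it six atoms from C4a (C4a–C8a–C1–O2–C3–C4) as the only primary C–H bond within reach of palladium on C4a; C4a is meta to the oxygens on C6 and C8, so electrophiles cannot address it, but it carries bromine readily.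
4. The ester comes from a Mitsunobu inversion joining 2,4-bis(benzyloxy)-6-bromobenzoic acid (Vilsmeier–Haack, then Pinnick) to a (2R,11S) mono-benzylated tridecane-2,11-diol.
5. The diol comes from 1-bromo-6-chlorohexane as a six-carbon linchpin between (S)-2-ethyloxirane and (R)-2-methyloxirane (two copper-catalysed Grignard openings); both stereocentres are bought with the epoxides.

Key step: step 7

Remark (assumption): isochromanone numbering (C1, O2, C3, C4, C4a, C5–C8, C8a; side chain C1′–C11′) is used for all intermediates, and 1,3-bis(benzyloxy)-5-bromobenzene and both enantiopure epoxides are taken as commercial. The (2S) descriptor of the ester carbinol becomes (3R) in the lactone without any spatial change, because C4 outranks C1′ once it is bonded to ring A.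

**Route**

Step 1
Reactants: 1 1-bromo-6-chlorohexane; 2 (2S)-2-ethyloxirane
Product: 4 (3S)-10-chlorodecan-3-ol, via 6-chlorohexylmagnesium bromide 3 (not isolated)
Conditions: Mg turnings, THF, 25–40 °C; then CuI (10 mol%), 2, −30 to 0 °C; aq NH4Cl
Reagents that add atoms: none
Why: Magnesium inserts into C–Br in preference to C–Cl, and the copper-catalysed Grignard opening of the terminal epoxide is an SN2 attack at the unsubstituted carbon, so the (S) carbinol centre (future C9′) is taken unchanged from 2.

Step 2
Reactants: 4 (3S)-10-chlorodecan-3-ol
Product: 5 benzyl (3S)-10-chlorodecan-3-yl ether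
Conditions: BnOC(=NH)CCl3 (1.5 equiv), TfOH (5 mol%), CH2Cl2–cyclohexane, 0 °C to rt
Reagents that add atoms: benzyl 2,2,2-trichloroacetimidate, N=C(OCc1ccccc1)C(Cl)(Cl)Cl
Why: Acid-catalysed O-benzylation with a trichloroacetimidate protects the secondary alcohol without base or halide salts, so the primary chloride is left untouched.

Step 3
Reactants: 5 benzyl (3S)-10-chlorodecan-3-yl ether; 6 (2R)-2-methyloxirane
Product: 8 (2R,11S)-11-(benzyloxy)tridecan-2-ol, via alkylmagnesium chloride 7 (not isolated)
Conditions: Mg turnings (I2-activated), THF, reflux; then CuI (10 mol%), 6, −30 to 0 °C; aq NH4Cl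
Reagents that add atoms: none
Why: Grignard formation from the primary chloride and copper-catalysed SN2 opening of the epoxide at its CH2 terminus add the last three carbons and deliver the (2R) methyl carbinol with the configuration of 6, the benzyl ether being inert to both operations.

Step 4
Reactants: 9 1,3-bis(benzyloxy)-5-bromobenzene
Product: 11 2,4-bis(benzyloxy)-6-bromobenzaldehyde, via aryl iminium salt 10 (not isolated)
Conditions: POCl3, DMF, 0 to 70 °C; then ice/H2O
Reagents that add atoms: N,N-dimethylformamide, CN(C)C=O; water, O
Why: Vilsmeier–Haack formylation is expected at the position para to one benzyloxy group and ortho to the other (next to bromine) and not at the more hindered site between the two benzyloxy groups, as is usual for resorcinol diethers.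

Step 5
Reactants: 11 2,4-bis(benzyloxy)-6-bromobenzaldehyde
Product: 12 2,4-bis(benzyloxy)-6-bromobenzoic acid
Conditions: NaClO2, NaH2PO4, 2-methylbut-2-ene, t-BuOH–H2O, rt
Reagents that add atoms: sodium chlorite, [Na+].[O-]Cl=O
Why: Pinnick oxidation converts the aldehyde to the acid chemoselectively, with 2-methylbut-2-ene scavenging hypochlorous acid so that the electron-rich ring is not chlorinated.

Step 6
Reactants: 12 2,4-bis(benzyloxy)-6-bromobenzoic acid; 8 (2R,11S)-11-(benzyloxy)tridecan-2-ol
Product: 13 (2S,11S)-11-(benzyloxy)tridecan-2-yl 2,4-bis(benzyloxy)-6-bromobenzoate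
Conditions: PPh3, DIAD, toluene, 0 °C to rt
Reagents that add atoms: none
Why: Mitsunobu esterification lets the hindered, doubly ortho-substituted carboxylate act as nucleophile at carbon, displacing the oxyphosphonium group by SN2 with inversion, which turns the (2R) alcohol into the (2S) ester that maps onto (3R) of the target.

Step 7
Reactants: 13 (2S,11S)-11-(benzyloxy)tridecan-2-yl 2,4-bis(benzyloxy)-6-bromobenzoate
Product: 14 (3R)-6,8-bis(benzyloxy)-3-[(9S)-9-(benzyloxy)undecyl]-3,4-dihydro-1H-isochromen-1-one
Conditions: Pd(OAc)2 (10 mol%), PCy3·HBF4 (20 mol%), PivOH (30 mol%), Cs2CO3 (1.5 equiv), mesitylene, 140 °C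
Reagents that add atoms: none
Why: Proposed new method: zerovalent palladium, formed from Pd(OAc)2 and PCy3, inserts into the C4a–Br bond, pivalate replaces bromide on palladium and removes a hydrogen of the terminal methyl group (future C4) by concerted metalation–deprotonation, and the resulting seven-membered aryl(alkyl)palladacycle undergoes C(sp2)–C(sp3) reductive elimination to forge C4–C4a. The closest known reaction types are the pivalate-assisted intramolecular C(sp3)–H arylation of aryl bromides at methyl groups, which builds indanes, dihydrobenzofurans and indolines, and the ester-tethered direct arylation of aryl 2-halobenzoates to benzo[c]chromen-6-ones, which passes through the same seven-membered palladacycle across a C(=O)–O link; new here is the reach of that palladacycle to an unactivated methyl C–H bond of an alkyl ester. Ring B, the six-membered lactone, is closed by this reductive elimination from the s-trans (E) rotamer of the ester, a minor conformer that should be populated at 140 °C. No stereocentre is created, and C3 and C9′ keep their configuration because no bond to either is made or broken and neither carries a hydrogen that carbonate can remove. The step needs site selectivity for the methyl group over the C3 methine, whose palladation through a six-membered palladacycle would lead to a phthalide, and over the C1′ methylene; the marked primary over secondary over tertiary preference of concerted metalation–deprotonation should secure it, and the benzyl ether C–H bonds, meta to palladium or remote in the chain, are out of reach.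

Step 8
Reactants: 14 (3R)-6,8-bis(benzyloxy)-3-[(9S)-9-(benzyloxy)undecyl]-3,4-dihydro-1H-isochromen-1-one
Product: 15 (3R)-6,8-dihydroxy-3-[(9S)-9-hydroxyundecyl]-3,4-dihydro-1H-isochromen-1-one
Conditions: H2 (1 atm), Pd/C (10 wt%), EtOAc–EtOH, rt
Reagents that add atoms: none
Why: Catalytic hydrogenolysis cleaves the two aryl benzyl ethers and the alkyl benzyl ether in one operation and touches neither the lactone nor the two stereocentres.

**Compound list**

1 | 1-bromo-6-chlorohexane | ClCCCCCCBr | starting material
2 | (2S)-2-ethyloxirane | CC[C@H]1CO1 | starting material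
3 | 6-chlorohexylmagnesium bromide | ClCCCCCC[Mg]Br | intermediate
4 | (3S)-10-chlorodecan-3-ol | CC[C@H](O)CCCCCCCCl | intermediate
5 | benzyl (3S)-10-chlorodecan-3-yl ether | CC[C@H](OCc1ccccc1)CCCCCCCCl | intermediate
6 | (2R)-2-methyloxirane | C[C@@H]1CO1 | starting material
7 | [(8S)-8-(benzyloxy)decyl]magnesium chloride | CC[C@H](OCc1ccccc1)CCCCCCC[Mg]Cl | intermediate
8 | (2R,11S)-11-(benzyloxy)tridecan-2-ol | CC[C@H](OCc1ccccc1)CCCCCCCC[C@@H](C)O | intermediate
9 | 1,3-bis(benzyloxy)-5-bromobenzene | Brc1cc(OCc2ccccc2)cc(OCc2ccccc2)c1 | starting material
10 | {[2,4-bis(benzyloxy)-6-bromophenyl]methylidene}dimethyliminium dichlorophosphate | C[N+](C)=Cc1c(Br)cc(OCc2ccccc2)cc1OCc1ccccc1.[O-]P(=O)(Cl)Cl | intermediate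
11 | 2,4-bis(benzyloxy)-6-bromobenzaldehyde | O=Cc1c(Br)cc(OCc2ccccc2)cc1OCc1ccccc1 | intermediate
12 | 2,4-bis(benzyloxy)-6-bromobenzoic acid | OC(=O)c1c(Br)cc(OCc2ccccc2)cc1OCc1ccccc1 | intermediate
13 | (2S,11S)-11-(benzyloxy)tridecan-2-yl 2,4-bis(benzyloxy)-6-bromobenzoate | CC[C@H](OCc1ccccc1)CCCCCCCC[C@H](C)OC(=O)c1c(Br)cc(OCc2ccccc2)cc1OCc1ccccc1 | intermediate
14 | (3R)-6,8-bis(benzyloxy)-3-[(9S)-9-(benzyloxy)undecyl]-3,4-dihydro-1H-isochromen-1-one | CC[C@H](OCc1ccccc1)CCCCCCCC[C@@H]1Cc2cc(OCc3ccccc3)cc(OCc3ccccc3)c2C(=O)O1 | intermediate
15 | (3R)-6,8-dihydroxy-3-[(9S)-9-hydroxyundecyl]-3,4-dihydro-1H-isochromen-1-one | CC[C@H](O)CCCCCCCC[C@@H]1Cc2cc(O)cc(O)c2C(=O)O1 | target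

**Step count**

Total steps: 8.
Longest linear sequence: 6 (steps 1, 2, 3, 6, 7, 8).

**Steps most likely to fail, with fallbacks**

Step 7 (Proposed new method). Risk: C–H cleavage across the ester tether may be slower than protodebromination of the arylpalladium species, or palladation of the C3 methine may overtake that of the methyl group. The fallback makes C4–C4a by known aryl-metal epoxide chemistry, a standard entry to 3-substituted 3,4-dihydroisocoumarins. It sets out from 12 and 5 and comes back at 14. Acid 12 would be methylated (MeI, K2CO3, DMF) to methyl 2,4-bis(benzyloxy)-6-bromobenzoate F1. Grignard reagent 7, made from 5 as in step 3, would be added to (R)-2-(chloromethyl)oxirane under CuI catalysis to give (2R,11S)-11-(benzyloxy)-1-chlorotridecan-2-ol F2. Closure with NaOH should give (2R)-2-[(9S)-9-(benzyloxy)undecyl]oxirane F3. Bromine–magnesium exchange on F1 (i-PrMgCl·LiCl, THF, −20 °C), followed by CuI-catalysed opening of F3 at its CH2 terminus, should give a magnesium alkoxide that lactonises onto the neighbouring methyl ester on warming (p-TsOH if needed), giving 14 with the (3R) centre taken from the epoxide.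

Step 6. Risk: elimination of the activated secondary alcohol, slow capture of the oxyphosphonium ion by the hindered carboxylate, and partial loss of inversion. The fallback forms the ester by acyl substitution with retention. It sets out from 12 and 5 and comes back at 13. Acid 12 would be converted with oxalyl chloride and catalytic DMF into 2,4-bis(benzyloxy)-6-bromobenzoyl chloride F4. Grignard reagent 7 (from 5) would open (2S)-2-methyloxirane under CuI catalysis to give (2S,11S)-11-(benzyloxy)tridecan-2-ol F5. The sodium alkoxide of F5 (NaH, THF) would then be acylated by F4, giving 13 without touching the carbinol carbon.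

Step 4. Risk: poor site selectivity of formylation (attack between the two benzyloxy groups) and acid-induced loss of a benzyl ether on heating. The fallback introduces the carboxyl carbon by halogenation and exchange. It sets out from 9 and comes back at 12, bypassing 11 and step 5. Bromination of 9 with NBS in MeCN, which avoids the position flanked by two alkoxy groups, should give 1,5-bis(benzyloxy)-2,3-dibromobenzene F6. Selective bromine–magnesium exchange (i-PrMgCl·LiCl, THF, −40 °C) is expected at the bromine flanked by benzyloxy and bromine, and trapping with CO2 and acidic work-up would give 12.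

**Further compounds**

F1 | step 7 | methyl 2,4-bis(benzyloxy)-6-bromobenzoate | COC(=O)c1c(Br)cc(OCc2ccccc2)cc1OCc1ccccc1
F2 | step 7 | (2R,11S)-11-(benzyloxy)-1-chlorotridecan-2-ol | CC[C@H](OCc1ccccc1)CCCCCCCC[C@@H](O)CCl
F3 | step 7 | (2R)-2-[(9S)-9-(benzyloxy)undecyl]oxirane | CC[C@H](OCc1ccccc1)CCCCCCCC[C@@H]1CO1
F4 | step 6 | 2,4-bis(benzyloxy)-6-bromobenzoyl chloride | ClC(=O)c1c(Br)cc(OCc2ccccc2)cc1OCc1ccccc1
F5 | step 6 | (2S,11S)-11-(benzyloxy)tridecan-2-ol | CC[C@H](OCc1ccccc1)CCCCCCCC[C@H](C)O
F6 | step 4 | 1,5-bis(benzyloxy)-2,3-dibromobenzene | Brc1cc(OCc2ccccc2)cc(OCc2ccccc2)c1Br
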